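**Plan**

1. Isolappaol A is read as three ferulate-type C6C3 units. Its γ-lactone (O1, C2=O, C3, C4, C5) is a 2,3-dibenzylsuccinate with one carboxyl reduced (C5), and the aryl ring of the C3 benzyl group carries the fused 2′-aryl-3′-hydroxymethyl-2′,3′-dihydrobenzofuran.
2. Cuts, in retrosynthetic order: lactone O1–C2 (lactonisation); lactone C3–C4 (oxidative heterocoupling of two 3-arylpropanoate enolates); dihydrofuran C2′–C3′ (Rh-carbenoid 1,5 C–H insertion); aryl–C3′ (Pd coupling with ethyl diazoacetate) and O1′–C2′ (phenol benzylation).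
3. Forward: the dihydrofuran ring closes first (step 5), the two halves are joined at C3–C4 (step 10), the lactone ring closes last (step 11), and one hydrogenolysis ends the route.
4. Feature that allows the key step: lactone C3 and C4 are each α to a carboxyl-level carbon (C2 and C5) and each bears an arylmethyl group. C3–C4 is therefore the α,α′ bond between two hydrocinnamate units, the 8–8′ bond that oxidative coupling forges in lignan biosynthesis, made here at the carboxylate oxidation level.
5. Stereochemistry: lactone C4 comes from an (S)-4-benzyloxazolidinone during the coupling and C3 from base equilibration to the trans-lactone; benzofuran C2′ comes from a chiral Rh(II) catalyst and C3′ from base equilibration to the trans ester.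

Key step: step 10

Assumption (step 5): the sense of induction of the N-phthaloyl-tert-leucinate Rh(II) catalysts is taken to follow that of simpler 2-(benzyloxy)aryl diazoacetates, which calls for the R-ligand series to reach 2′S; the S-series catalyst is used instead if the sense proves opposite on this substrate.

Remark: lithium enolates, alkoxides and the rhodium carbenoid are treated as reactive forms of the numbered compounds and carry no numbers of their own.

**Route**

Step 1
Reactants: 1 3-(4-hydroxy-3-methoxyphenyl)propanoic acid (dihydroferulic acid)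
Product: 2 tert-butyl 3-(4-hydroxy-3-methoxyphenyl)propanoate
Conditions: Me2NCH(OtBu)2 (4 equiv), PhMe, 80 °C
Reagents that add atoms: N,N-dimethylformamide di-tert-butyl acetal, CN(C)C(OC(C)(C)C)OC(C)(C)C
Why: Acetal-mediated esterification tert-butylates the carboxylic acid through its carboxylate/alkoxyiminium ion pair while the much less acidic guaiacol OH should stay free.

Step 2
Reactants: 2 tert-butyl 3-(4-hydroxy-3-methoxyphenyl)propanoate
Product: 3 tert-butyl 3-(4-hydroxy-3-iodo-5-methoxyphenyl)propanoate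
Conditions: I2 (1.05 equiv), NaHCO3, THF/H2O, 0 °C to rt
Reagents that add atoms: iodine, II
Why: Electrophilic aromatic iodination of the phenolate should go to the only open ortho/para site of the strongest donor (para is blocked by the side chain, the other ortho site by OMe), as in the iodination of vanillin at C5.

Step 3
Reactants: 3 tert-butyl 3-(4-hydroxy-3-iodo-5-methoxyphenyl)propanoate; 4 [4-(benzyloxy)-3-methoxyphenyl]methanol
Product: 5 tert-butyl 3-(4-{[4-(benzyloxy)-3-methoxybenzyl]oxy}-3-iodo-5-methoxyphenyl)propanoate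
Conditions: PPh3, DIAD, THF, 0 °C to rt
Reagents that add atoms: none
Why: Mitsunobu etherification of an acidic ortho-iodophenol with a primary electron-rich benzylic alcohol is neutral and should leave the tert-butyl ester and the aryl iodide untouched.

Step 4
Reactants: 5 tert-butyl 3-(4-{[4-(benzyloxy)-3-methoxybenzyl]oxy}-3-iodo-5-methoxyphenyl)propanoate; 6 ethyl diazoacetate
Product: 7 ethyl 2-(2-{[4-(benzyloxy)-3-methoxybenzyl]oxy}-5-(3-tert-butoxy-3-oxopropyl)-3-methoxyphenyl)-2-diazoacetate
Conditions: Pd(PPh3)4 (5 mol%), Ag2CO3 (0.5 equiv), Et3N (1.3 equiv), PhMe, rt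
Reagents that add atoms: none
Why: Pd(0)-catalysed cross-coupling of an aryl iodide with the C–H bond of ethyl diazoacetate (oxidative addition, silver-assisted palladation of the diazo carbon, reductive elimination with the diazo group retained) should give the donor/acceptor diazo ester in one step.

Step 5
Reactants: 7 ethyl 2-(2-{[4-(benzyloxy)-3-methoxybenzyl]oxy}-5-(3-tert-butoxy-3-oxopropyl)-3-methoxyphenyl)-2-diazoacetate
Product: 9 ethyl (2S,3S)-2-[4-(benzyloxy)-3-methoxyphenyl]-5-(3-tert-butoxy-3-oxopropyl)-7-methoxy-2,3-dihydro-1-benzofuran-3-carboxylate (trans), via cis ester 8 (not isolated)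
Conditions: Rh2(R-PTTL)4 (2 mol%), PhMe, −78 to −40 °C; then NaOEt (0.2 equiv), EtOH, rt
Reagents that add atoms: none
Why: Rh(II)-carbenoid intramolecular 1,5 C–H insertion into the O-benzylic methylene (activated by the ether oxygen and the electron-rich aryl group) closes the dihydrofuran ring with C2′ set by the chiral catalyst in the cis ester, and catalytic ethoxide then epimerises the ester-bearing C3′ to the more stable trans ester without touching C2′, because ring-opening β-elimination is stereoelectronically disfavoured (the enolate π orbital is orthogonal to the ring C–O bond).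

Step 6
Reactants: 9 ethyl (2S,3S)-2-[4-(benzyloxy)-3-methoxyphenyl]-5-(3-tert-butoxy-3-oxopropyl)-7-methoxy-2,3-dihydro-1-benzofuran-3-carboxylate
Product: 10 tert-butyl 3-[(2S,3R)-2-[4-(benzyloxy)-3-methoxyphenyl]-3-(hydroxymethyl)-7-methoxy-2,3-dihydro-1-benzofuran-5-yl]propanoate
Conditions: LiBH4 (1.5 equiv), THF, MeOH (1 equiv), 0 °C to rt
Reagents that add atoms: none
Why: Chemoselective borohydride reduction should take the activated α-aryl ethyl ester and spare the hindered tert-butyl ester; no stereocentre is touched (the descriptor at C3′ changes only through CIP priorities).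

Step 7
Reactants: 10 tert-butyl 3-[(2S,3R)-2-[4-(benzyloxy)-3-methoxyphenyl]-3-(hydroxymethyl)-7-methoxy-2,3-dihydro-1-benzofuran-5-yl]propanoate
Product: 11 tert-butyl 3-[(2S,3R)-2-[4-(benzyloxy)-3-methoxyphenyl]-3-[(benzyloxy)methyl]-7-methoxy-2,3-dihydro-1-benzofuran-5-yl]propanoate
Conditions: NaH, BnBr, Bu4NI (cat.), THF/DMF, 0 °C
Reagents that add atoms: benzyl bromide, BrCc1ccccc1
Why: Williamson benzylation of the primary alkoxide at 0 °C should outrun enolisation of the tert-butyl ester and removes the last acidic O–H before the enolate chemistry, with the same hydrogenolysable group on all three hydroxyls.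

Step 8
Reactants: 1 3-(4-hydroxy-3-methoxyphenyl)propanoic acid
Product: 13 3-[4-(benzyloxy)-3-methoxyphenyl]propanoic acid, via benzyl ester 12 (not isolated)
Conditions: BnBr (2.2 equiv), K2CO3, DMF, 60 °C; then NaOH, MeOH/H2O, 60 °C; HCl work-up
Reagents that add atoms: benzyl bromide, BrCc1ccccc1
Why: Exhaustive O-benzylation (Williamson ether synthesis) followed by saponification of the benzyl ester in the same pot should leave the phenol protected and the acid free.

Step 9
Reactants: 13 3-[4-(benzyloxy)-3-methoxyphenyl]propanoic acid; 14 (4S)-4-benzyl-1,3-oxazolidin-2-one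
Product: 16 (4S)-4-benzyl-3-{3-[4-(benzyloxy)-3-methoxyphenyl]propanoyl}-1,3-oxazolidin-2-one, via mixed pivalic anhydride 15 (not isolated)
Conditions: PivCl, Et3N, THF, −20 °C; then 14, LiCl, −20 °C to rt
Reagents that add atoms: pivaloyl chloride, CC(C)(C)C(=O)Cl (atoms kept only in 15)
Why: N-Acylation of the oxazolidinone through the mixed pivalic anhydride under LiCl/Et3N activation is the standard mild entry to N-acyloxazolidinones; the auxiliary stereocentre is bought.

Step 10
Reactants: 16 (4S)-4-benzyl-3-{3-[4-(benzyloxy)-3-methoxyphenyl]propanoyl}-1,3-oxazolidin-2-one; 11 tert-butyl 3-[(2S,3R)-2-[4-(benzyloxy)-3-methoxyphenyl]-3-[(benzyloxy)methyl]-7-methoxy-2,3-dihydro-1-benzofuran-5-yl]propanoate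
Product: 17 tert-butyl (2RS,3R)-3-{[(4S)-4-benzyl-2-oxo-1,3-oxazolidin-3-yl]carbonyl}-4-[4-(benzyloxy)-3-methoxyphenyl]-2-({(2S,3R)-2-[4-(benzyloxy)-3-methoxyphenyl]-3-[(benzyloxy)methyl]-7-methoxy-2,3-dihydro-1-benzofuran-5-yl}methyl)butanoate
Conditions: 16 (1.3 equiv), 11 (1.0 equiv), LDA (2.3 equiv), THF, −78 °C; then Fe(acac)3 (2.2 equiv), −78 °C to rt
Reagents that add atoms: none
Why: LDA converts both partners into lithium enolates (the chelated Z-enolate of imide 16 and the ester enolate of 11) that form a mixed aggregate; Fe(III) removes one electron from one enolate, the α-carbonyl radical is trapped by the other enolate inside the aggregate, and a second one-electron oxidation gives the 2,3-disubstituted succinate. The closest known reaction type is the intermolecular oxidative heterocoupling of N-acyloxazolidinone enolates with ester enolates by Fe(III) or Cu(II) salts, which has been applied to unsymmetrical 2,3-dibenzylsuccinates en route to dibenzylbutyrolactone lignans. No ring closes here; the bond formed is C3–C4 of the future lactone, which is closed in step 11. The imide α-carbon (future lactone C4) should be set R by the auxiliary, whose benzyl group blocks one face of the chelated Z-enolate as in oxazolidinone enolate alkylations, whereas the ester α-carbon (future C3) forms without control and is corrected by equilibration in step 11. The step needs cross- over homo-coupling, which heteroaggregation, the different oxidation potentials of imide and ester enolates and a modest excess of the cheap imide should secure, and it needs a single deprotonation site in 11, which is guaranteed because the benzofuran C3′ carboxylate was reduced and benzylated beforehand, leaving only the C–H α to the tert-butyl ester acidic. The benzyl ethers, the electron-rich arenes and the dihydrobenzofuran should be inert to LDA at −78 °C and to the mild Fe(III) oxidant.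

Step 11
Reactants: 17 tert-butyl (2RS,3R)-3-{[(4S)-4-benzyl-2-oxo-1,3-oxazolidin-3-yl]carbonyl}-4-[4-(benzyloxy)-3-methoxyphenyl]-2-({(2S,3R)-2-[4-(benzyloxy)-3-methoxyphenyl]-3-[(benzyloxy)methyl]-7-methoxy-2,3-dihydro-1-benzofuran-5-yl}methyl)butanoate
Product: 19 (3R,4R)-4-[4-(benzyloxy)-3-methoxybenzyl]-3-({(2S,3R)-2-[4-(benzyloxy)-3-methoxyphenyl]-3-[(benzyloxy)methyl]-7-methoxy-2,3-dihydro-1-benzofuran-5-yl}methyl)oxolan-2-one (tri-O-benzyl isolappaol A), via hydroxy ester 18 (not isolated)
Conditions: LiBH4, THF, MeOH (1 equiv), 0 °C; then DBU, PhMe, 90 °C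
Reagents that add atoms: none
Why: Reductive cleavage of the N-acyloxazolidinone by LiBH4 should give the primary alcohol faster than the tert-butyl ester is attacked, and DBU then drives 5-exo lactonisation with loss of tert-butanol and equilibrates the enolisable C3, so that both C2-epimers of 17 converge on the thermodynamically preferred 3,4-trans lactone (C4 fixed, C3 relayed from it).

Step 12
Reactants: 19 (3R,4R)-4-[4-(benzyloxy)-3-methoxybenzyl]-3-({(2S,3R)-2-[4-(benzyloxy)-3-methoxyphenyl]-3-[(benzyloxy)methyl]-7-methoxy-2,3-dihydro-1-benzofuran-5-yl}methyl)oxolan-2-one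
Product: 20 isolappaol A, (3R,4R)-4-(4-hydroxy-3-methoxybenzyl)-3-{[(2S,3R)-2-(4-hydroxy-3-methoxyphenyl)-3-(hydroxymethyl)-7-methoxy-2,3-dihydro-1-benzofuran-5-yl]methyl}oxolan-2-one
Conditions: H2 (1 atm), 10% Pd/C, EtOAc/MeOH, rt
Reagents that add atoms: none
Why: Pd-catalysed hydrogenolysis should remove the two aryl benzyl ethers and the primary alkyl benzyl ether under neutral conditions at room temperature, under which the lactone, its trans stereocentres and the cyclic 2′-aryl C–O bond of the dihydrobenzofuran are expected to persist.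

**Compound list**

1 | 3-(4-hydroxy-3-methoxyphenyl)propanoic acid (dihydroferulic acid) | COc1cc(CCC(=O)O)ccc1O | starting material
2 | tert-butyl 3-(4-hydroxy-3-methoxyphenyl)propanoate | COc1cc(CCC(=O)OC(C)(C)C)ccc1O | intermediate
3 | tert-butyl 3-(4-hydroxy-3-iodo-5-methoxyphenyl)propanoate | COc1cc(CCC(=O)OC(C)(C)C)cc(I)c1O | intermediate
4 | [4-(benzyloxy)-3-methoxyphenyl]methanol | COc1cc(CO)ccc1OCc1ccccc1 | starting material
5 | tert-butyl 3-(4-{[4-(benzyloxy)-3-methoxybenzyl]oxy}-3-iodo-5-methoxyphenyl)propanoate | COc1cc(CCC(=O)OC(C)(C)C)cc(I)c1OCc1ccc(OCc2ccccc2)c(OC)c1 | intermediate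
6 | ethyl diazoacetate | CCOC(=O)C=[N+]=[N-] | starting material
7 | ethyl 2-(2-{[4-(benzyloxy)-3-methoxybenzyl]oxy}-5-(3-tert-butoxy-3-oxopropyl)-3-methoxyphenyl)-2-diazoacetate | COc1cc(CCC(=O)OC(C)(C)C)cc(C(=[N+]=[N-])C(=O)OCC)c1OCc1ccc(OCc2ccccc2)c(OC)c1 | intermediate
8 | ethyl (2S,3R)-2-[4-(benzyloxy)-3-methoxyphenyl]-5-(3-tert-butoxy-3-oxopropyl)-7-methoxy-2,3-dihydro-1-benzofuran-3-carboxylate (cis) | CC(C)(C)OC(=O)CCc1cc(OC)c2c(c1)[C@@H](C(=O)OCC)[C@@H](c1ccc(OCc3ccccc3)c(OC)c1)O2 | intermediate
9 | ethyl (2S,3S)-2-[4-(benzyloxy)-3-methoxyphenyl]-5-(3-tert-butoxy-3-oxopropyl)-7-methoxy-2,3-dihydro-1-benzofuran-3-carboxylate (trans) | CC(C)(C)OC(=O)CCc1cc(OC)c2c(c1)[C@H](C(=O)OCC)[C@@H](c1ccc(OCc3ccccc3)c(OC)c1)O2 | intermediate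
10 | tert-butyl 3-[(2S,3R)-2-[4-(benzyloxy)-3-methoxyphenyl]-3-(hydroxymethyl)-7-methoxy-2,3-dihydro-1-benzofuran-5-yl]propanoate | CC(C)(C)OC(=O)CCc1cc(OC)c2c(c1)[C@H](CO)[C@@H](c1ccc(OCc3ccccc3)c(OC)c1)O2 | intermediate
11 | tert-butyl 3-[(2S,3R)-2-[4-(benzyloxy)-3-methoxyphenyl]-3-[(benzyloxy)methyl]-7-methoxy-2,3-dihydro-1-benzofuran-5-yl]propanoate | CC(C)(C)OC(=O)CCc1cc(OC)c2c(c1)[C@H](COCc1ccccc1)[C@@H](c1ccc(OCc3ccccc3)c(OC)c1)O2 | intermediate
12 | benzyl 3-[4-(benzyloxy)-3-methoxyphenyl]propanoate | COc1cc(CCC(=O)OCc2ccccc2)ccc1OCc1ccccc1 | intermediate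
13 | 3-[4-(benzyloxy)-3-methoxyphenyl]propanoic acid | COc1cc(CCC(=O)O)ccc1OCc1ccccc1 | intermediate
14 | (4S)-4-benzyl-1,3-oxazolidin-2-one | O=C1N[C@@H](Cc2ccccc2)CO1 | starting material
15 | 3-[4-(benzyloxy)-3-methoxyphenyl]propanoic pivalic anhydride | COc1cc(CCC(=O)OC(=O)C(C)(C)C)ccc1OCc1ccccc1 | intermediate
16 | (4S)-4-benzyl-3-{3-[4-(benzyloxy)-3-methoxyphenyl]propanoyl}-1,3-oxazolidin-2-one | COc1cc(CCC(=O)N2[C@@H](Cc3ccccc3)COC2=O)ccc1OCc1ccccc1 | intermediate
17 | tert-butyl (2RS,3R)-3-{[(4S)-4-benzyl-2-oxo-1,3-oxazolidin-3-yl]carbonyl}-4-[4-(benzyloxy)-3-methoxyphenyl]-2-({(2S,3R)-2-[4-(benzyloxy)-3-methoxyphenyl]-3-[(benzyloxy)methyl]-7-methoxy-2,3-dihydro-1-benzofuran-5-yl}methyl)butanoate (epimers at C2, drawn without that descriptor) | CC(C)(C)OC(=O)C(Cc1cc(OC)c2c(c1)[C@H](COCc1ccccc1)[C@@H](c1ccc(OCc3ccccc3)c(OC)c1)O2)[C@@H](Cc1ccc(OCc2ccccc2)c(OC)c1)C(=O)N1[C@@H](Cc2ccccc2)COC1=O | intermediate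
18 | tert-butyl (2RS,3R)-4-[4-(benzyloxy)-3-methoxyphenyl]-3-(hydroxymethyl)-2-({(2S,3R)-2-[4-(benzyloxy)-3-methoxyphenyl]-3-[(benzyloxy)methyl]-7-methoxy-2,3-dihydro-1-benzofuran-5-yl}methyl)butanoate (epimers at C2) | CC(C)(C)OC(=O)C(Cc1cc(OC)c2c(c1)[C@H](COCc1ccccc1)[C@@H](c1ccc(OCc3ccccc3)c(OC)c1)O2)[C@@H](Cc1ccc(OCc2ccccc2)c(OC)c1)CO | intermediate
19 | (3R,4R)-4-[4-(benzyloxy)-3-methoxybenzyl]-3-({(2S,3R)-2-[4-(benzyloxy)-3-methoxyphenyl]-3-[(benzyloxy)methyl]-7-methoxy-2,3-dihydro-1-benzofuran-5-yl}methyl)oxolan-2-one | COc1cc(C[C@H]2COC(=O)[C@@H]2Cc2cc(OC)c3c(c2)[C@H](COCc2ccccc2)[C@@H](c2ccc(OCc4ccccc4)c(OC)c2)O3)ccc1OCc1ccccc1 | intermediate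
20 | isolappaol A | COc1cc(C[C@H]2COC(=O)[C@@H]2Cc2cc(OC)c3c(c2)[C@H](CO)[C@@H](c2ccc(O)c(OC)c2)O3)ccc1O | target

**Count and risks**

Total steps: 12. Longest linear sequence: 10 (steps 1–7, then 10–12); steps 8–9 form the second branch.

Steps most likely to fail:

1. Step 10. Homodimerisation of either enolate or incomplete oxidation may outrun cross-coupling, and facial control at the imide carbon may erode. The fallback sets out from 11 and returns at 18, replacing the oxidative coupling by a polar, catalyst-controlled allylation. Eugenol is O-benzylated (BnBr, K2CO3, DMF) to 4-allyl-1-(benzyloxy)-2-methoxybenzene F1. Cross-metathesis of this with (Z)-but-2-ene-1,4-diyl dimethyl biscarbonate (second-generation Ru–NHC catalyst, CH2Cl2, 40 °C) should give (E)-4-[4-(benzyloxy)-3-methoxyphenyl]but-2-en-1-yl methyl carbonate F2. Ester 11 is converted (LDA, TMSCl, THF, −78 °C) into its trimethylsilyl ketene acetal F3. Iridium-catalysed branched-selective asymmetric allylic substitution of F2 by F3 ([Ir(cod)Cl]2, a BINOL-derived phosphoramidite, alkoxide or fluoride activation) should then give the branched pent-4-enoate F4 as a mixture at the ester α-carbon; the ligand enantiomer is chosen to give the configuration of lactone C4. Ozonolysis at −78 °C with NaBH4 work-up passes through the aldehyde F5 and should deliver hydroxy ester 18, which enters the DBU stage of step 11.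

2. Step 5. Enantioselection at C2′ may be insufficient or of the opposite sense, and carbene dimerisation may compete at low temperature. The fallback sets out from 7 and returns at 10, replacing catalyst control by resolution. Rh2(OAc)4 in CH2Cl2 followed by the same ethoxide equilibration should give the racemic trans ester, that is 9 together with the ent-trans ester F7, formed through 8 and the ent-cis ester F6. LiBH4 as in step 6 gives 10 together with the ent-alcohol F8. Lipase-catalysed acylation (vinyl acetate, Pseudomonas cepacia lipase, screened so that the unwanted enantiomer reacts) should leave 10 unreacted and remove the other enantiomer as the ent-acetate F9. Alcohol 10 re-enters at step 7; the same resolution can upgrade material of partial enantiopurity from the catalytic step.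

3. Step 4. Palladium-carbene decomposition of the diazo ester (dimerisation, loss of N2) may outrun coupling at the hindered ortho-alkoxy aryl iodide. The fallback sets out from 5 and returns at 7 in two conventional steps. Reformatsky–Negishi coupling of 5 with BrZnCH2CO2Et (Pd2(dba)3, XPhos, THF, 60 °C) should give the ethyl arylacetate F10. Regitz diazo transfer (p-ABSA, DBU, MeCN, 0 °C to rt), selective for the more acidic arylacetate CH2 over the tert-butyl propanoate, then gives 7.

**Further compounds**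

F1 | step 10 | 4-allyl-1-(benzyloxy)-2-methoxybenzene | C=CCc1ccc(OCc2ccccc2)c(OC)c1
F2 | step 10 | (E)-4-[4-(benzyloxy)-3-methoxyphenyl]but-2-en-1-yl methyl carbonate | COC(=O)OC/C=C/Cc1ccc(OCc2ccccc2)c(OC)c1
F3 | step 10 | trimethylsilyl ketene acetal of 11 (tert-butyl trimethylsilyl acetal, alkene geometry not defined) | CC(C)(C)OC(O[Si](C)(C)C)=CCc1cc(OC)c2c(c1)[C@H](COCc1ccccc1)[C@@H](c1ccc(OCc3ccccc3)c(OC)c1)O2
F4 | step 10 | tert-butyl (2RS,3S)-3-[4-(benzyloxy)-3-methoxybenzyl]-2-({(2S,3R)-2-[4-(benzyloxy)-3-methoxyphenyl]-3-[(benzyloxy)methyl]-7-methoxy-2,3-dihydro-1-benzofuran-5-yl}methyl)pent-4-enoate | CC(C)(C)OC(=O)C(Cc1cc(OC)c2c(c1)[C@H](COCc1ccccc1)[C@@H](c1ccc(OCc3ccccc3)c(OC)c1)O2)[C@@H](Cc1ccc(OCc2ccccc2)c(OC)c1)C=C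
F5 | step 10 | tert-butyl (2RS,3R)-4-[4-(benzyloxy)-3-methoxyphenyl]-3-formyl-2-({(2S,3R)-2-[4-(benzyloxy)-3-methoxyphenyl]-3-[(benzyloxy)methyl]-7-methoxy-2,3-dihydro-1-benzofuran-5-yl}methyl)butanoate | CC(C)(C)OC(=O)C(Cc1cc(OC)c2c(c1)[C@H](COCc1ccccc1)[C@@H](c1ccc(OCc3ccccc3)c(OC)c1)O2)[C@@H](Cc1ccc(OCc2ccccc2)c(OC)c1)C=O
F6 | step 5 | ethyl (2R,3S)-2-[4-(benzyloxy)-3-methoxyphenyl]-5-(3-tert-butoxy-3-oxopropyl)-7-methoxy-2,3-dihydro-1-benzofuran-3-carboxylate (ent-cis ester) | CC(C)(C)OC(=O)CCc1cc(OC)c2c(c1)[C@H](C(=O)OCC)[C@H](c1ccc(OCc3ccccc3)c(OC)c1)O2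
F7 | step 5 | ethyl (2R,3R)-2-[4-(benzyloxy)-3-methoxyphenyl]-5-(3-tert-butoxy-3-oxopropyl)-7-methoxy-2,3-dihydro-1-benzofuran-3-carboxylate (ent-trans ester) | CC(C)(C)OC(=O)CCc1cc(OC)c2c(c1)[C@@H](C(=O)OCC)[C@H](c1ccc(OCc3ccccc3)c(OC)c1)O2
F8 | step 5 | tert-butyl 3-[(2R,3S)-2-[4-(benzyloxy)-3-methoxyphenyl]-3-(hydroxymethyl)-7-methoxy-2,3-dihydro-1-benzofuran-5-yl]propanoate (ent-alcohol) | CC(C)(C)OC(=O)CCc1cc(OC)c2c(c1)[C@@H](CO)[C@H](c1ccc(OCc3ccccc3)c(OC)c1)O2
F9 | step 5 | tert-butyl 3-[(2R,3S)-3-(acetoxymethyl)-2-[4-(benzyloxy)-3-methoxyphenyl]-7-methoxy-2,3-dihydro-1-benzofuran-5-yl]propanoate (ent-acetate) | CC(C)(C)OC(=O)CCc1cc(OC)c2c(c1)[C@@H](COC(C)=O)[C@H](c1ccc(OCc3ccccc3)c(OC)c1)O2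
F10 | step 4 | ethyl 2-(2-{[4-(benzyloxy)-3-methoxybenzyl]oxy}-5-(3-tert-butoxy-3-oxopropyl)-3-methoxyphenyl)acetate | CCOC(=O)Cc1cc(CCC(=O)OC(C)(C)C)cc(OC)c1OCc1ccc(OCc2ccccc2)c(OC)c1
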